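**Plan**
Ring letters: A is the methoxy ring, B the para-linked ring, C the phenol ring, D the meta-linked ring. Ring D is numbered D1 (aryloxy carbon) to D6, with the bridge CH2 on D3.
Enabling feature: on ring D the ether oxygen (D1) and the bridge carbon (D3) are 1,3-related. A 3-alkylcyclobutenone and an alkynyl ether build a benzene ring with exactly this pattern, at the cost of one extra OH on D5.
Retrosynthesis: put back the D5 hydroxyl and a benzyl group on the ring C phenol, then cut D1–D2, D4–D5 and D5–D6. This gives a cyclobutenone on the ring A bridge and an ethynyl ether on the ring C oxygen.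
Further cuts: the cyclobutenone C3–CH2 bond (alkyllithium plus 3-ethoxycyclobutenone), the B–C ethylene bridge (Wittig, then diimide) and the A–O–B ether (SNAr).
Forward: A and B are joined, then C is added with its oxygen carrying a 1,2-dichlorovinyl group as latent alkyne. The alkyne is released and the cyclobutenone is attached last. One thermal step then closes ring D and the 19-membered ring, and deoxygenation and debenzylation finish.
Stereochemistry: the target has no stereocentre and no fixed alkene. The stilbene E/Z mixture and the racemic transients all converge.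

Key step: step 12

Remark on the order of events: a ketene-based cyclobutenone synthesis would attack an ethynyl ether, and the n-BuLi that releases the ethynyl ether would destroy a cyclobutenone. The alkyne is therefore freed first, and the enone is brought in afterwards as a C4 electrophile that stays masked until a mild acid step.

**Step 1**
Reactants: 1 (3-hydroxy-4-methoxyphenyl)acetic acid
Product: 2 2-(3-hydroxy-4-methoxyphenyl)ethanol
Conditions: BH3·THF (3 equiv), THF, 0 °C to rt; aqueous work-up
Reagents that add atoms: none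
Why: Chemoselective borane reduction of a carboxylic acid runs through the acyloxyborane and should leave the phenol and the aryl methyl ether unchanged after hydrolytic work-up.

**Step 2**
Reactants: 2 2-(3-hydroxy-4-methoxyphenyl)ethanol; 3 4-fluorobenzaldehyde
Product: 4 4-[5-(2-hydroxyethyl)-2-methoxyphenoxy]benzaldehyde
Conditions: K2CO3, DMF, 120 °C
Reagents that add atoms: none
Why: In this nucleophilic aromatic substitution (SNAr) K2CO3 ionises only the phenol and the para-formyl group activates the fluoride, so the A–O–B ether should form without protecting the primary alcohol.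

**Step 3**
Reactants: 5 4-(benzyloxy)-3-hydroxybenzaldehyde
Product: 6 4-(benzyloxy)-3-{[(E)-1,2-dichloroethenyl]oxy}benzaldehyde
Conditions: Cl2C=CHCl, K2CO3, DMF, 70 °C
Reagents that add atoms: trichloroethylene ClC=C(Cl)Cl
Why: Anti addition of a phenoxide to dichloroacetylene formed in situ is the standard entry to aryl (E)-1,2-dichlorovinyl ethers, and aldehyde and benzyl ether are inert to K2CO3.

**Step 4**
Reactants: 6 4-(benzyloxy)-3-{[(E)-1,2-dichloroethenyl]oxy}benzaldehyde
Product: 7 (4-(benzyloxy)-3-{[(E)-1,2-dichloroethenyl]oxy}phenyl)methanol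
Conditions: NaBH4, MeOH–THF, 0 °C
Reagents that add atoms: none
Why: Borohydride reduction of an aromatic aldehyde is fast at 0 °C and does not touch the chlorinated enol ether or the benzyl ether.

**Step 5**
Reactants: 7 (4-(benzyloxy)-3-{[(E)-1,2-dichloroethenyl]oxy}phenyl)methanol
Product: 8 (4-(benzyloxy)-3-{[(E)-1,2-dichloroethenyl]oxy}benzyl)triphenylphosphonium bromide
Conditions: PPh3·HBr, MeCN, reflux
Reagents that add atoms: triphenylphosphine hydrobromide [Br-].c1ccc(cc1)[PH+](c1ccccc1)c1ccccc1
Why: Direct phosphonium salt formation from a benzylic alcohol is helped by the para-benzyloxy group, which stabilises the benzylic cation, while the electron-poor dichlorovinyl ether is too weakly basic to be protonated.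

**Step 6**
Reactants: 8 (4-(benzyloxy)-3-{[(E)-1,2-dichloroethenyl]oxy}benzyl)triphenylphosphonium bromide; 4 4-[5-(2-hydroxyethyl)-2-methoxyphenoxy]benzaldehyde
Product: 10 A–B–C stilbene bearing the dichlorovinyl ether (E/Z mixture), via phosphonium ylide 9 (not isolated)
Conditions: K2CO3, 18-crown-6 (cat.), CH2Cl2, reflux
Reagents that add atoms: none
Why: Wittig olefination with a semi-stabilised benzylic ylide under mild solid–liquid conditions tolerates the free alcohol and the dichlorovinyl ether, and the alkene geometry does not matter because the double bond is saturated next.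

**Step 7**
Reactants: 10 A–B–C stilbene bearing the dichlorovinyl ether (E/Z mixture)
Product: 11 A–B–C bibenzyl bearing the dichlorovinyl ether
Conditions: TsNHNH2, NaOAc, DME–H2O, reflux
Reagents that add atoms: none
Why: Diimide reduction delivers hydrogen in a concerted way to the unhindered 1,2-disubstituted stilbene bond, whereas the trisubstituted chloroalkene reacts far more slowly and the benzyl ether and C–Cl bonds cannot be hydrogenolysed by this reagent.

**Step 8**
Reactants: 11 A–B–C bibenzyl bearing the dichlorovinyl ether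
Product: 13 2-[3-(4-{2-[4-(benzyloxy)-3-(ethynyloxy)phenyl]ethyl}phenoxy)-4-methoxyphenyl]ethanol, via dilithium alkoxide acetylide 12 (not isolated)
Conditions: n-BuLi (3.5 equiv), THF, −78 to −40 °C; sat. aq NH4Cl, −78 °C
Reagents that add atoms: none
Why: Dehydrochlorination followed by chlorine–lithium exchange is the established conversion of 1,2-dichlorovinyl ethers into alkynyl ethers; the alcohol only consumes one equivalent of base, benzylic and ortho lithiation are slow at this temperature, and the product should be kept cold and used promptly.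

**Step 9**
Reactants: 13 2-[3-(4-{2-[4-(benzyloxy)-3-(ethynyloxy)phenyl]ethyl}phenoxy)-4-methoxyphenyl]ethanol
Product: 15 1-(benzyloxy)-2-(ethynyloxy)-4-(2-{4-[5-(2-iodoethyl)-2-methoxyphenoxy]phenyl}ethyl)benzene, via mesylate 14 (not isolated)
Conditions: MsCl, Et3N, CH2Cl2, 0 °C; solvent exchange; NaI, acetone, 40 °C
Reagents that add atoms: methanesulfonyl chloride CS(=O)(=O)Cl (retained only in 14); sodium iodide [Na+].[I-]
Why: Sulfonylation under amine-buffered conditions and Finkelstein displacement are neutral to basic throughout and avoid free halogen, so the acid- and electrophile-sensitive ethynyl ether should survive.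

**Step 10**
Reactants: 16 ethoxyacetylene
Product: 17 3-ethoxycyclobut-2-en-1-one
Conditions: ketene gas (from acetone, hot-wire pyrolysis), CH2Cl2, 0 °C
Reagents that add atoms: ketene C=C=O (generated from acetone CC(C)=O)
Why: The [2+2] cycloaddition of ketene with an electron-rich alkynyl ether is regioselective, because the unsubstituted alkyne carbon bonds to the ketene carbonyl carbon, and it gives the vinylogous ester directly.

**Step 11**
Reactants: 15 1-(benzyloxy)-2-(ethynyloxy)-4-(2-{4-[5-(2-iodoethyl)-2-methoxyphenoxy]phenyl}ethyl)benzene; 17 3-ethoxycyclobut-2-en-1-one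
Product: 20 3-{2-[3-(4-{2-[4-(benzyloxy)-3-(ethynyloxy)phenyl]ethyl}phenoxy)-4-methoxyphenyl]ethyl}cyclobut-2-en-1-one, via alkyl acetylide dilithium species 18 (not isolated), via tertiary carbinol 19 (not isolated)
Conditions: MeLi (1.0 equiv), Et2O–THF, −78 °C; t-BuLi (2.0 equiv), −78 °C; 17 (1.0 equiv), −78 °C; sat. aq NH4Cl, −78 °C; then PPTS (cat.), THF–H2O, 0 °C
Reagents that add atoms: water O
Why: This is a Stork–Danheiser-type 1,2-addition and transposition on a four-membered vinylogous ester: MeLi first stores the acetylenic C–H as an inert acetylide, iodine–lithium exchange gives the far more reactive alkyllithium, enolisation of 17 is disfavoured because it would create a cyclobutadiene-like enolate, and the doubly activated carbinol ionises under acid too weak to hydrate an aryl ethynyl ether.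

**Step 12**
Reactants: 20 3-{2-[3-(4-{2-[4-(benzyloxy)-3-(ethynyloxy)phenyl]ethyl}phenoxy)-4-methoxyphenyl]ethyl}cyclobut-2-en-1-one
Product: 25 O-benzyl macrocycle carrying an extra hydroxyl on D5, via vinylketene 21 (not isolated), via macrocyclic alkenylcyclobutenone 22 (not isolated), via dienylketene 23 (not isolated), via cyclohexadienone 24 (not isolated)
Conditions: toluene (degassed, base-washed glass, final 1 mM), 110 °C, syringe-pump addition over 20 h, then 4 h
Reagents that add atoms: none
Why: Proposed new method: at 110 °C the cyclobutenone of 20 opens in a reversible four-electron electrocyclic reaction to vinylketene 21, the unsubstituted and nucleophilic alkyne carbon of the ethynyl ether attacks the ketene carbonyl carbon, and the resulting [2+2] cycloaddition gives alkenylcyclobutenone 22, which opens again to dienylketene 23, closes to cyclohexadienone 24 and tautomerises to phenol 25. The closest known reaction type is the bimolecular Danheiser benzannulation of cyclobutenones with alkynyl ethers, which has not yet been asked to close a large ring. The 19-membered ring closes in the ketene–alkyne [2+2] cycloaddition, through the D1–D2 bond between the oxygen-bearing alkyne carbon and the ketene alpha carbon, and ring D closes in the six-electron electrocyclisation that rejoins the ketene carbon (D5) to the terminal methylene carbon (D4). No stereocentre survives, since the one sp3 ring carbon of racemic 22 becomes trigonal in the next ring opening. The step needs head-to-tail regiochemistry, which the polarity match between the electrophilic ketene carbon and the electron-rich alkyne terminus enforces, so that aryloxy group and bridge end up meta on ring D whatever the tether prefers. It also needs ring closure to beat oligomerisation, which pseudo-high dilution, the reversible storage of 21 as 20, the lack of a retro-ene path in an aryl ethynyl ether and the irreversible aromatisation should secure.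

**Step 13**
Reactants: 25 O-benzyl macrocycle carrying an extra hydroxyl on D5
Product: 26 D5 aryl triflate of the O-benzyl macrocycle
Conditions: Tf2O, pyridine, CH2Cl2, 0 °C
Reagents that add atoms: trifluoromethanesulfonic anhydride O=S(=O)(OS(=O)(=O)C(F)(F)F)C(F)(F)F
Why: O-sulfonylation of the only free hydroxyl group in the molecule is a routine activation of a phenol for reductive removal.

**Step 14**
Reactants: 26 D5 aryl triflate of the O-benzyl macrocycle
Product: 27 O-benzyl macrocycle
Conditions: Pd(OAc)2 (5 mol %), 1,3-bis(diphenylphosphino)propane, HCO2H, Et3N, DMF, 80 °C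
Reagents that add atoms: none
Why: In the palladium-catalysed formate reduction of aryl triflates, oxidative addition to zerovalent palladium, formate exchange, loss of CO2 and reductive elimination replace C–O by C–H, and the homogeneous catalyst leaves the benzyl ether and the diaryl ethers alone.

**Step 15**
Reactants: 27 O-benzyl macrocycle
Product: 28 target CNP0132125.0
Conditions: H2 (1 atm), Pd/C (10 wt %), EtOAc–MeOH, rt
Reagents that add atoms: none
Why: Catalytic hydrogenolysis cleaves the aryl benzyl ether selectively, because the methyl ether, the diaryl ethers and the saturated bridges are inert under these conditions.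

**Compound list**
1 | (3-hydroxy-4-methoxyphenyl)acetic acid | COc1ccc(CC(=O)O)cc1O | starting material
2 | 2-(3-hydroxy-4-methoxyphenyl)ethanol | COc1ccc(CCO)cc1O | intermediate
3 | 4-fluorobenzaldehyde | O=Cc1ccc(F)cc1 | starting material
4 | 4-[5-(2-hydroxyethyl)-2-methoxyphenoxy]benzaldehyde | COc1ccc(CCO)cc1Oc1ccc(C=O)cc1 | intermediate
5 | 4-(benzyloxy)-3-hydroxybenzaldehyde | O=Cc1ccc(OCc2ccccc2)c(O)c1 | starting material
6 | 4-(benzyloxy)-3-{[(E)-1,2-dichloroethenyl]oxy}benzaldehyde | Cl/C=C(/Cl)Oc1cc(C=O)ccc1OCc1ccccc1 | intermediate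
7 | (4-(benzyloxy)-3-{[(E)-1,2-dichloroethenyl]oxy}phenyl)methanol | Cl/C=C(/Cl)Oc1cc(CO)ccc1OCc1ccccc1 | intermediate
8 | (4-(benzyloxy)-3-{[(E)-1,2-dichloroethenyl]oxy}benzyl)triphenylphosphonium bromide | Cl/C=C(/Cl)Oc1cc(C[P+](c2ccccc2)(c2ccccc2)c2ccccc2)ccc1OCc1ccccc1.[Br-] | intermediate
9 | benzylidene triphenylphosphorane derived from 8 | Cl/C=C(/Cl)Oc1cc(C=P(c2ccccc2)(c2ccccc2)c2ccccc2)ccc1OCc1ccccc1 | intermediate
10 | 2-[3-(4-{2-[4-(benzyloxy)-3-{[(E)-1,2-dichloroethenyl]oxy}phenyl]ethenyl}phenoxy)-4-methoxyphenyl]ethanol, E/Z mixture at the stilbene bond | Cl/C=C(/Cl)Oc1cc(C=Cc2ccc(Oc3cc(CCO)ccc3OC)cc2)ccc1OCc1ccccc1 | intermediate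
11 | 2-[3-(4-{2-[4-(benzyloxy)-3-{[(E)-1,2-dichloroethenyl]oxy}phenyl]ethyl}phenoxy)-4-methoxyphenyl]ethanol | Cl/C=C(/Cl)Oc1cc(CCc2ccc(Oc3cc(CCO)ccc3OC)cc2)ccc1OCc1ccccc1 | intermediate
12 | dilithium salt of 13 (lithium alkoxide and lithium aryloxyacetylide) | COc1ccc(CCO[Li])cc1Oc1ccc(CCc2ccc(OCc3ccccc3)c(OC#C[Li])c2)cc1 | intermediate
13 | 2-[3-(4-{2-[4-(benzyloxy)-3-(ethynyloxy)phenyl]ethyl}phenoxy)-4-methoxyphenyl]ethanol | COc1ccc(CCO)cc1Oc1ccc(CCc2ccc(OCc3ccccc3)c(OC#C)c2)cc1 | intermediate
14 | methanesulfonate of 13 | COc1ccc(CCOS(C)(=O)=O)cc1Oc1ccc(CCc2ccc(OCc3ccccc3)c(OC#C)c2)cc1 | intermediate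
15 | 1-(benzyloxy)-2-(ethynyloxy)-4-(2-{4-[5-(2-iodoethyl)-2-methoxyphenoxy]phenyl}ethyl)benzene | COc1ccc(CCI)cc1Oc1ccc(CCc2ccc(OCc3ccccc3)c(OC#C)c2)cc1 | intermediate
16 | ethoxyacetylene | CCOC#C | starting material
17 | 3-ethoxycyclobut-2-en-1-one | CCOC1=CC(=O)C1 | intermediate
18 | dilithium species from 15 (2-arylethyllithium and lithium aryloxyacetylide) | COc1ccc(CC[Li])cc1Oc1ccc(CCc2ccc(OCc3ccccc3)c(OC#C[Li])c2)cc1 | intermediate
19 | 1-(2-arylethyl)-3-ethoxycyclobut-2-en-1-ol, racemic, aryl being the A–B–C unit of 15 | COc1ccc(CCC2(O)C=C(OCC)C2)cc1Oc1ccc(CCc2ccc(OCc3ccccc3)c(OC#C)c2)cc1 | intermediate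
20 | 3-{2-[3-(4-{2-[4-(benzyloxy)-3-(ethynyloxy)phenyl]ethyl}phenoxy)-4-methoxyphenyl]ethyl}cyclobut-2-en-1-one | COc1ccc(CCC2=CC(=O)C2)cc1Oc1ccc(CCc2ccc(OCc3ccccc3)c(OC#C)c2)cc1 | intermediate
21 | vinylketene from ring opening of 20 (3-methylene-5-arylpent-1-en-1-one) | COc1ccc(CCC(=C)C=C=O)cc1Oc1ccc(CCc2ccc(OCc3ccccc3)c(OC#C)c2)cc1 | intermediate
22 | macrocyclic 3-aryloxy-4-alkenylcyclobut-2-en-1-one, racemic | COc1ccc2cc1Oc1ccc(cc1)CCc1ccc(OCc3ccccc3)c(c1)OC1=CC(=O)C1C(=C)CC2 | intermediate
23 | macrocyclic (E)-dienylketene, ketenyl and alkenyl groups cis | COc1ccc2cc1Oc1ccc(cc1)CCc1ccc(OCc3ccccc3)c(c1)O/C(C=C=O)=C/C(=C)CC2 | intermediate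
24 | macrocyclic 3-aryloxy-5-alkylcyclohexa-2,4-dien-1-one | COc1ccc2cc1Oc1ccc(cc1)CCc1ccc(OCc3ccccc3)c(c1)OC1=CC(=O)CC(=C1)CC2 | intermediate
25 | O-benzyl macrocycle with hydroxyl on D5 | COc1ccc2cc1Oc1ccc(cc1)CCc1ccc(OCc3ccccc3)c(c1)Oc1cc(O)cc(c1)CC2 | intermediate
26 | D5 trifluoromethanesulfonate of 25 | COc1ccc2cc1Oc1ccc(cc1)CCc1ccc(OCc3ccccc3)c(c1)Oc1cc(OS(=O)(=O)C(F)(F)F)cc(c1)CC2 | intermediate
27 | O-benzyl macrocycle | COc1ccc2cc1Oc1ccc(cc1)CCc1ccc(OCc3ccccc3)c(c1)Oc1cccc(c1)CC2 | intermediate
28 | CNP0132125.0, macrocyclic bis(bibenzyl) diether | COc1ccc2cc1Oc1ccc(cc1)CCc1ccc(O)c(c1)Oc1cccc(c1)CC2 | target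

**Step count**
Total step count: 15.
Longest linear sequence: 12 steps from 5 (steps 3 to 9 and 11 to 15).

**Steps most likely to fail**

Step 12. The vinylketene may be consumed by intermolecular union with the alkyne of a second molecule or by acylation of the phenol already formed. The ethynyl ether may also decay thermally before a productive conformer is reached.

The fallback builds ring D bimolecularly and closes the large ring by cross-coupling. It sets out from 15.
- KOt-Bu in THF at 0 °C eliminates HI to give the ring A styrene F1.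
- Commercial 3-bromocyclobutanone and Bu3N give cyclobut-2-en-1-one F2.
- Heating F1 with F2 in toluene is an ordinary Danheiser benzannulation and should give the 3-aryloxyphenol F3. Its new hydroxyl sits on D3, where the bridge belongs.
- Tf2O and pyridine convert F3 into the aryl triflate F4.
- 9-BBN hydroborates the styrene to the B-alkyl borane F5.
- Slow addition of F5 to PdCl2(dppf) and Cs2CO3 in DMF–THF–H2O at 60 °C closes the ring by a macrocyclic B-alkyl Suzuki–Miyaura coupling.

The route is rejoined at 27, so 25 and 26 are bypassed.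

Step 11. Proton transfer may quench the alkyllithium, the acetylide terminus may compete for the ketone, and the ethynyl ether may be hydrated during the acid transposition.

The fallback replaces in situ protection by a real protecting group. It sets out from 15.
- MeLi at −78 °C followed by Me3SiCl gives the C-silylated iodide F6.
- t-BuLi then produces a single carbanionic site, the alkyllithium F7.
- F7 adds to 17 to give the silylated carbinol F8.
- Methanol added to the cold mixture forms LiOMe, which removes the silyl group while the enone is still masked and base-stable.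

The route is rejoined at 19, which is transposed to 20 as before.

Step 10. Ketene may dimerise, and the strained, volatile product may polymerise or be lost on isolation.

The fallback uses a ketene made in solution and then removes its halogens. It sets out from 16.
- Dichloroketene, formed from trichloroacetyl chloride and Zn–Cu couple in Et2O–DME, adds to 16 to give 4,4-dichloro-3-ethoxycyclobut-2-en-1-one F9.
- Zn, AcOH and TMEDA in EtOH remove both chlorines.

The route is rejoined at 17.

**Further compounds**
F1 | step 12 | 1-(benzyloxy)-4-(2-{4-[5-ethenyl-2-methoxyphenoxy]phenyl}ethyl)-2-(ethynyloxy)benzene | COc1ccc(C=C)cc1Oc1ccc(CCc2ccc(OCc3ccccc3)c(OC#C)c2)cc1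
F2 | step 12 | cyclobut-2-en-1-one | O=C1C=CC1
F3 | step 12 | 3-[2-(benzyloxy)-5-(2-{4-[5-ethenyl-2-methoxyphenoxy]phenyl}ethyl)phenoxy]phenol | COc1ccc(C=C)cc1Oc1ccc(CCc2ccc(OCc3ccccc3)c(Oc3cccc(O)c3)c2)cc1
F4 | step 12 | trifluoromethanesulfonate of F3 | COc1ccc(C=C)cc1Oc1ccc(CCc2ccc(OCc3ccccc3)c(Oc3cccc(OS(=O)(=O)C(F)(F)F)c3)c2)cc1
F5 | step 12 | B-(2-arylethyl)-9-borabicyclo[3.3.1]nonane from F4 | COc1ccc(CCB2C3CCCC2CCC3)cc1Oc1ccc(CCc2ccc(OCc3ccccc3)c(Oc3cccc(OS(=O)(=O)C(F)(F)F)c3)c2)cc1
F6 | step 11 | C-trimethylsilyl derivative of iodide 15 | COc1ccc(CCI)cc1Oc1ccc(CCc2ccc(OCc3ccccc3)c(OC#C[Si](C)(C)C)c2)cc1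
F7 | step 11 | 2-arylethyllithium from F6 | COc1ccc(CC[Li])cc1Oc1ccc(CCc2ccc(OCc3ccccc3)c(OC#C[Si](C)(C)C)c2)cc1
F8 | step 11 | C-trimethylsilyl derivative of carbinol 19, racemic | COc1ccc(CCC2(O)C=C(OCC)C2)cc1Oc1ccc(CCc2ccc(OCc3ccccc3)c(OC#C[Si](C)(C)C)c2)cc1
F9 | step 10 | 4,4-dichloro-3-ethoxycyclobut-2-en-1-one | CCOC1=CC(=O)C1(Cl)Cl
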